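## Retrosynthetic overview

1. The target is the head-to-tail dimer of one C15 styrene. Cutting the CH(CH3)–CH= bond of the butene linker, which carries the only stereocentre, gives two molecules of one vinylarene.
2. Both 2,2-dimethyl-2H-pyran rings are cut together back to aryl 1,1-dimethylpropargyl ethers (Claisen / [1,5]-H shift / oxa-6π), so the monomer is an O-propargylated 2-vinylphenol.
3. Monomer: aldehyde 1 + phosphonium salt 2 → vinylphenol 3; 3 + propargylic chloride 4 → ether 5.
4. Key operation in one flask: chiral-acid dimerisation of 5 → dimer 6 (C–C bond, E-alkene, (S) centre), then heating → 7 → 8.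
5. Ring order: both benzene rings are bought; the two pyran rings are formed last and together, in step 3.

Assumption: the sense of induction of the new dimerisation cannot be predicted, so the route is written for the catalyst enantiomer giving (S); the first run shows which one that is.

## Route

Step 1
Reactants: 1 2-hydroxy-4,6-dimethoxybenzaldehyde; 2 methyltriphenylphosphonium bromide
Product: 3 2-ethenyl-3,5-dimethoxyphenol
Conditions: 2 (1.3 equiv), KOt-Bu (2.4 equiv), THF, 0 °C to rt; aq NH4Cl
Reagents that add atoms: methyltriphenylphosphonium bromide 2, C[P+](c1ccccc1)(c1ccccc1)c1ccccc1.[Br-]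
Why: Wittig methylenation; the first equivalent of base only makes the phenoxide, and the non-stabilised ylide still adds to the aldehyde as it does with salicylaldehyde itself, giving the 2-vinylphenol without a protecting group (no stereocentre; the product is kept cold and away from acid).

Step 2
Reactants: 3 2-ethenyl-3,5-dimethoxyphenol; 4 3-chloro-3-methylbut-1-yne
Product: 5 2-ethenyl-1,5-dimethoxy-3-[(2-methylbut-3-yn-2-yl)oxy]benzene
Conditions: 4 (1.5 equiv), DBU (1.6 equiv), CuCl2·2H2O (1 mol %), MeCN, 0 °C to rt
Reagents that add atoms: 3-chloro-3-methylbut-1-yne 4, CC(C)(Cl)C#C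
Why: copper-catalysed O-propargylation of a phenol with a tertiary propargylic chloride (copper acetylide/allenylidene-type electrophile), the standard entry to aryl 1,1-dimethylpropargyl ethers; the basic, cold conditions leave the styrene untouched, no Claisen rearrangement occurs below about 100 °C, and capping the phenol blocks the flavan-forming cyclisation that a free 2-vinylphenol undergoes on dimerisation.

Step 3
Reactants: 5 2-ethenyl-1,5-dimethoxy-3-[(2-methylbut-3-yn-2-yl)oxy]benzene (two molecules)
Product: 8 (S,E)-1,3-bis(5,7-dimethoxy-2,2-dimethyl-2H-chromen-8-yl)but-1-ene, via head-to-tail dimer 6 (not isolated), via bis(allenylphenol) 7 (not isolated)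
Conditions: IDPi (imidodiphosphorimidate acid, 3,3'-bis[3,5-bis(trifluoromethyl)phenyl]-BINOL arms, N-triflyl core; 2 mol %) of the handedness that delivers (S)-6, PhMe, −40 °C; then PhNEt2 (0.5 equiv), PhMe (0.02 M), sealed tube, 150 °C
Reagents that add atoms: none
Why: Proposed new method: the confined chiral acid protonates the terminal CH2 of one molecule of 5 to a 2,4,6-trialkoxy-stabilised 1-arylethyl cation held as a contact ion pair in the chiral anion, the CH2 terminus of a second molecule of 5 adds to one face of this cation (this C–C bond formation sets the (S) centre) and the new benzylic cation loses a proton to the anion to give the conjugated (E)-alkene of 6, indane-type cyclisation being blocked because both ortho positions are substituted; the closest known reaction types are the acid-catalysed head-to-tail dimerisation of electron-rich styrenes to (E)-1,3-diarylbut-1-enes and asymmetric counteranion-directed catalysis of styrene-derived benzylic cations by imidodiphosphorimidate acids; once PhNEt2 has neutralised the acid, the rest is known chemistry, a twofold aryl propargyl ether Claisen rearrangement (each ether has one free ortho position) with re-aromatisation to 7, then on each arm a [1,5]-hydrogen shift and oxa-6π electrocyclisation, which closes both pyran rings in the same heating period, splits nothing off (every atom of two molecules of 5 is in 8) and leaves the stereocentre alone because no acid or strong base is present.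

## Compound list

1 | 2-hydroxy-4,6-dimethoxybenzaldehyde | O=Cc1c(O)cc(OC)cc1OC | starting material
2 | methyltriphenylphosphonium bromide | C[P+](c1ccccc1)(c1ccccc1)c1ccccc1.[Br-] | starting material
3 | 2-ethenyl-3,5-dimethoxyphenol | C=Cc1c(O)cc(OC)cc1OC | intermediate
4 | 3-chloro-3-methylbut-1-yne | CC(C)(Cl)C#C | starting material
5 | 2-ethenyl-1,5-dimethoxy-3-[(2-methylbut-3-yn-2-yl)oxy]benzene | C=Cc1c(OC)cc(OC)cc1OC(C)(C)C#C | intermediate
6 | (S,E)-1,3-bis{2,4-dimethoxy-6-[(2-methylbut-3-yn-2-yl)oxy]phenyl}but-1-ene | COc1cc(OC)c(/C=C/[C@H](C)c2c(OC)cc(OC)cc2OC(C)(C)C#C)c(OC(C)(C)C#C)c1 | intermediate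
7 | (S,E)-1,3-bis[2-hydroxy-4,6-dimethoxy-3-(3-methylbuta-1,2-dien-1-yl)phenyl]but-1-ene (both arms after Claisen rearrangement and re-aromatisation) | COc1cc(OC)c(/C=C/[C@H](C)c2c(OC)cc(OC)c(C=C=C(C)C)c2O)c(O)c1C=C=C(C)C | intermediate
8 | (S,E)-1,3-bis(5,7-dimethoxy-2,2-dimethyl-2H-chromen-8-yl)but-1-ene | COc1cc(OC)c(/C=C/[C@H](C)c2c(OC)cc(OC)c3c2OC(C)(C)C=C3)c2c1C=CC(C)(C)O2 | target

## Step count and risks

Total step count: 3. Longest linear sequence: 3 (1 → 3 → 5 → 8).

Steps most likely to fail, most risky first:

1. Step 3. The dimerisation stage is new: the ee may be low, trimers or ether cleavage may compete, and the one-flask heating relies on complete neutralisation of the acid. The fallback sets out from 3 and comes back at 6. Compound 3 is dimerised with a chiral phosphoric acid, (R)-TRIP (5 mol %), PhMe, 0 °C, in the hydrogen-bond-directed ortho-quinone methide manifold. This formal [4+2] closes to the cis-flavan (2S,4S)-2-(2-hydroxy-4,6-dimethoxyphenyl)-5,7-dimethoxy-4-methylchromane F1 and sets C4 under better precedented control. KOt-Bu (2.5 equiv), THF, 50 °C then opens the pyran ring of F1 through the quinone methide of the free phenoxide, the pathway by which flavan-3-ols epimerise in base. This erases C2 and, after tautomerisation and NH4Cl quench, gives the bis-phenol (S,E)-2,2'-(but-1-ene-1,3-diyl)bis(3,5-dimethoxyphenol) F2. Twofold O-propargylation of F2 with 4 under the conditions of step 2 gives 6, which is now isolated and heated as in the second stage of step 3 to give 8.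

2. Step 2. The tertiary propargylation of a hindered, polymerisable vinylphenol may stall or give C-alkylation. The fallback sets out from 3 and comes back at 5. Fibrate-type O-alkylation (ethyl 2-bromo-2-methylpropanoate, Cs2CO3, DMF, 60 °C), which tolerates hindered phenols, gives ethyl 2-(2-ethenyl-3,5-dimethoxyphenoxy)-2-methylpropanoate F3. Reduction with i-Bu2AlH (CH2Cl2, −78 °C) gives 2-(2-ethenyl-3,5-dimethoxyphenoxy)-2-methylpropanal F4. Ohira–Bestmann homologation (dimethyl (1-diazo-2-oxopropyl)phosphonate, K2CO3, MeOH, rt) converts the aldehyde into the terminal alkyne 5.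

3. Step 1. The phenoxide of 1 is a poor electrophile for the ylide, and 3 is acid-sensitive. The fallback sets out from 1 and comes back at 3. Me3SiCH2MgCl (2.5 equiv, THF, 0 °C) adds to the magnesium-chelated aldehyde to give racemic 1-(2-hydroxy-4,6-dimethoxyphenyl)-2-(trimethylsilyl)ethan-1-ol F5. KH (2.2 equiv, THF, 0 °C to rt) then effects Peterson syn-elimination under purely basic conditions, giving 3 after NH4Cl quench.

## Further compounds

F1 | step 3 | (2S,4S)-2-(2-hydroxy-4,6-dimethoxyphenyl)-5,7-dimethoxy-4-methylchromane | C[C@H]1C[C@@H](c2c(O)cc(OC)cc2OC)Oc2cc(OC)cc(OC)c21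
F2 | step 3 | (S,E)-2,2'-(but-1-ene-1,3-diyl)bis(3,5-dimethoxyphenol) | COc1cc(O)c(/C=C/[C@H](C)c2c(O)cc(OC)cc2OC)c(OC)c1
F3 | step 2 | ethyl 2-(2-ethenyl-3,5-dimethoxyphenoxy)-2-methylpropanoate | CCOC(=O)C(C)(C)Oc1cc(OC)cc(OC)c1C=C
F4 | step 2 | 2-(2-ethenyl-3,5-dimethoxyphenoxy)-2-methylpropanal | O=CC(C)(C)Oc1cc(OC)cc(OC)c1C=C
F5 | step 1 | 1-(2-hydroxy-4,6-dimethoxyphenyl)-2-(trimethylsilyl)ethan-1-ol (racemic) | COc1cc(O)c(C(O)C[Si](C)(C)C)c(OC)c1
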